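With the chain numbered from the ketone carbon C1, the aryl–C1 bond and the C10=C11 and C12=C13 alkenes are cut, leaving a C1–C10 unit in which C1 and the C9 oxygen flank the Z C6=C7 alkene. An ester between O9 and C1 places that alkene in a ten-membered lactone ring, so one ring-closing metathesis of the open-chain diene ester 6 (the hept-6-enoate of an (R)-homoallylic alcohol derived from (S)-glycidol) forms C6=C7 and lets the ring dictate cis geometry. The lactone then masks the C9 hydroxyl during two Wittig reactions and finally acylates lithiated, MOM-protected phloroglucinol.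

Key step: step 4

Remark: C9 of the target is R. O-Alkylation of (S)-glycidol changes the CIP descriptor of its stereocentre to R without changing its geometry, because the ranking of the two CH2 groups is reversed in the ether; the glycidyl ether 2 is therefore named R.

Step 1
Reactants: 1 (S)-glycidol
Product: 2 (R)-2-[(4-methoxybenzyloxy)methyl]oxirane
Conditions: NaH, 4-methoxybenzyl chloride, Bu4NI (cat.), THF/DMF, 0 °C → rt
Reagents that add atoms: 4-methoxybenzyl chloride, COc1ccc(CCl)cc1
Why: Williamson etherification of the primary alkoxide breaks no bond at the epoxide stereocentre, which is carried over unchanged.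

Step 2
Reactants: 2 (R)-2-[(4-methoxybenzyloxy)methyl]oxirane; 3 vinylmagnesium bromide
Product: 4 (R)-1-(4-methoxybenzyloxy)pent-4-en-2-ol
Conditions: CuI (10 mol %), THF, −30 → 0 °C; then aq NH4Cl
Reagents that add atoms: none
Why: Copper-catalysed Grignard opening of a terminal epoxide is an SN2 attack at the unsubstituted CH2, so the carbinol carbon (future C9) is not touched and stays R.

Step 3
Reactants: 4 (R)-1-(4-methoxybenzyloxy)pent-4-en-2-ol; 5 hept-6-enoic acid
Product: 6 (R)-1-(4-methoxybenzyloxy)pent-4-en-2-yl hept-6-enoate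
Conditions: DCC, DMAP (cat.), CH2Cl2, 0 °C → rt
Reagents that add atoms: none
Why: Steglich esterification (carbodiimide activation, DMAP acyl transfer) acylates the secondary alcohol at oxygen and leaves the C–O bond of the stereocentre intact.

Step 4
Reactants: 6 (R)-1-(4-methoxybenzyloxy)pent-4-en-2-yl hept-6-enoate
Product: 7 (7Z,10R)-10-[(4-methoxybenzyloxy)methyl]-3,4,5,6,9,10-hexahydro-2H-oxecin-2-one
Conditions: second-generation Grubbs catalyst (H2IMes)(PCy3)Cl2Ru=CHPh (5–10 mol %, in portions), 1,4-benzoquinone (10 mol %), CH2Cl2 (about 1 mM), reflux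
Reagents that add atoms: none
Why: Ring-closing olefin metathesis: the ruthenium benzylidene exchanges onto one terminal alkene of 6, the second alkene of the same molecule undergoes [2+2] addition to a ruthenacyclobutane, and retro-[2+2] expels ethylene and leaves the endocyclic alkene. The closest known reaction type is ring-closing metathesis to ten-membered unsaturated lactones of the decanolide class. The one ring formed, the ten-membered lactone (O9 and C1–C9), closes by head-to-head union of the two vinyl groups, so that C6 and C7 become the ring alkene carbons and ethylene is the only by-product. No stereocentre is created; C9 is a spectator and keeps its R configuration. The step needs Z over E at C6=C7 and ring closure over oligomerisation: the cis isomer of a ten-membered cycloalkene lactone carries less strain than the trans isomer, and because (H2IMes)(PCy3)Cl2Ru=CHPh re-opens and re-closes the product the mixture should drift towards Z, while high dilution favours the intramolecular path. 1,4-Benzoquinone is added to intercept ruthenium hydrides that would otherwise shift the alkene and contract the ring.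

Step 5
Reactants: 7 (7Z,10R)-10-[(4-methoxybenzyloxy)methyl]-3,4,5,6,9,10-hexahydro-2H-oxecin-2-one
Product: 8 (7Z,10R)-10-(hydroxymethyl)-3,4,5,6,9,10-hexahydro-2H-oxecin-2-one
Conditions: DDQ, CH2Cl2/pH 7 phosphate buffer, 0 °C → rt
Reagents that add atoms: none
Why: Oxidative cleavage of the 4-methoxybenzyl ether by DDQ (hydride abstraction, hydrolysis of the oxocarbenium ion) runs at neutral pH, so the lactone, the isolated Z-alkene and the stereocentre should survive and no base is present to drive acyl migration to the primary hydroxyl.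

Step 6
Reactants: 8 (7Z,10R)-10-(hydroxymethyl)-3,4,5,6,9,10-hexahydro-2H-oxecin-2-one
Product: 9 (7Z,10R)-2-oxo-3,4,5,6,9,10-hexahydro-2H-oxecine-10-carbaldehyde (lactone numbering kept)
Conditions: Dess–Martin periodinane, CH2Cl2, 0 °C → rt; used crude
Reagents that add atoms: none
Why: Dess–Martin oxidation gives the aldehyde under non-basic conditions, so the α-acyloxy stereocentre should not epimerise.

Step 7
Reactants: 9 (7Z,10R)-2-oxo-3,4,5,6,9,10-hexahydro-2H-oxecine-10-carbaldehyde; 10 (triphenylphosphoranylidene)acetaldehyde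
Product: 11 (7Z,10R)-10-[(E)-3-oxoprop-1-enyl]-3,4,5,6,9,10-hexahydro-2H-oxecin-2-one
Conditions: toluene, rt → 40 °C
Reagents that add atoms: none
Why: Wittig olefination with a stabilised formyl ylide should give the E-enal (C10=C11), and the neutral ylide neither epimerises the α-acyloxy aldehyde nor attacks the lactone.

Step 8
Reactants: 12 (Z)-hex-3-en-1-ol
Product: 13 (Z)-1-iodohex-3-ene
Conditions: iodine, PPh3, imidazole, CH2Cl2, 0 °C → rt
Reagents that add atoms: iodine, [I][I]
Why: Appel-type iodination converts the primary alcohol to the iodide by SN2 displacement of the oxyphosphonium group without touching the Z-alkene.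

Step 9
Reactants: 13 (Z)-1-iodohex-3-ene
Product: 14 [(Z)-hex-3-enyl]triphenylphosphonium iodide
Conditions: PPh3, MeCN, reflux
Reagents that add atoms: triphenylphosphine, c1ccc(cc1)P(c1ccccc1)c1ccccc1
Why: SN2 quaternisation of triphenylphosphine by a primary iodide gives the phosphonium salt and leaves the alkene geometry alone.

Step 10
Reactants: 11 (7Z,10R)-10-[(E)-3-oxoprop-1-enyl]-3,4,5,6,9,10-hexahydro-2H-oxecin-2-one; 14 [(Z)-hex-3-enyl]triphenylphosphonium iodide
Product: 16 (7Z,10R)-10-[(1E,3Z,6Z)-nona-1,3,6-trienyl]-3,4,5,6,9,10-hexahydro-2H-oxecin-2-one, via (Z)-hex-3-enylidenetriphenylphosphorane 15 (not isolated)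
Conditions: NaN(SiMe3)2 (slightly less than 14), THF, −78 °C; then 11, −78 → −20 °C
Reagents that add atoms: none
Why: Z-selective Wittig olefination of a non-stabilised ylide under lithium-free conditions forms the cis-oxaphosphetane kinetically and so the C12=C13 Z-alkene, the aldehyde reacting far faster than the lactone carbonyl at low temperature and C9 staying untouched.

Step 11
Reactants: 17 phloroglucinol
Product: 18 1,3,5-tris(methoxymethoxy)benzene
Conditions: NaH, chloromethyl methyl ether, DMF, 0 °C → rt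
Reagents that add atoms: chloromethyl methyl ether, COCCl
Why: Williamson-type O-alkylation of the phenoxides with a hard chloromethyl ether gives the tris-acetal, which carries the directing groups for the next lithiation.

Step 12
Reactants: 16 (7Z,10R)-10-[(1E,3Z,6Z)-nona-1,3,6-trienyl]-3,4,5,6,9,10-hexahydro-2H-oxecin-2-one; 18 1,3,5-tris(methoxymethoxy)benzene
Product: 20 (6Z,9R,10E,12Z,15Z)-9-hydroxy-1-[2,4,6-tris(methoxymethoxy)phenyl]octadeca-6,10,12,15-tetraen-1-one, via 2-lithio-1,3,5-tris(methoxymethoxy)benzene 19 (not isolated)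
Conditions: n-BuLi, THF, 0 °C; then 16 (aryllithium in excess), −78 → −30 °C; aq NH4Cl
Reagents that add atoms: none
Why: Directed ortho-lithiation of 18 between two methoxymethoxy groups followed by nucleophilic acyl substitution on the lactone should stop at the ketone, because the 2,6-disubstituted aryl ketone is too hindered for a second addition; the C9–O bond is never broken, so C9 stays R and the ring oxygen emerges as the free hydroxyl.

Step 13
Reactants: 20 (6Z,9R,10E,12Z,15Z)-9-hydroxy-1-[2,4,6-tris(methoxymethoxy)phenyl]octadeca-6,10,12,15-tetraen-1-one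
Product: 22 (6Z,9R,10E,12Z,15Z)-9-hydroxy-1-(2,4,6-trihydroxyphenyl)octadeca-6,10,12,15-tetraen-1-one, via tetrakis(trimethylsilyl) ether 21 (not isolated)
Conditions: Me3SiOTf, 2,2′-bipyridyl (both in excess), CH2Cl2 or MeCN, 0 °C → rt; then H2O, THF, rt
Reagents that add atoms: none
Why: Silyl triflate/2,2′-bipyridyl cleavage of aromatic methoxymethyl ethers exchanges each aryl O–CH2OMe for aryl O–SiMe3 (and silylates the C9 hydroxyl) without protic acid, and water then hydrolyses the labile trimethylsilyl ethers, so the ionisable dienylic C9 centre and the Z-alkenes should not be disturbed.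

Compound list
1 | (S)-glycidol | OC[C@H]1CO1 | starting material
2 | (R)-2-[(4-methoxybenzyloxy)methyl]oxirane | COc1ccc(COC[C@H]2CO2)cc1 | intermediate
3 | vinylmagnesium bromide | C=C[Mg]Br | starting material
4 | (R)-1-(4-methoxybenzyloxy)pent-4-en-2-ol | COc1ccc(COC[C@H](O)CC=C)cc1 | intermediate
5 | hept-6-enoic acid | C=CCCCCC(=O)O | starting material
6 | (R)-1-(4-methoxybenzyloxy)pent-4-en-2-yl hept-6-enoate | COc1ccc(COC[C@H](OC(=O)CCCCC=C)CC=C)cc1 | intermediate
7 | (7Z,10R)-10-[(4-methoxybenzyloxy)methyl]-3,4,5,6,9,10-hexahydro-2H-oxecin-2-one | COc1ccc(COC[C@H]2C/C=C\CCCCC(=O)O2)cc1 | intermediate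
8 | (7Z,10R)-10-(hydroxymethyl)-3,4,5,6,9,10-hexahydro-2H-oxecin-2-one | OC[C@H]1C/C=C\CCCCC(=O)O1 | intermediate
9 | (7Z,10R)-2-oxo-3,4,5,6,9,10-hexahydro-2H-oxecine-10-carbaldehyde | O=C[C@H]1C/C=C\CCCCC(=O)O1 | intermediate
10 | (triphenylphosphoranylidene)acetaldehyde | O=CC=P(c1ccccc1)(c1ccccc1)c1ccccc1 | starting material
11 | (7Z,10R)-10-[(E)-3-oxoprop-1-enyl]-3,4,5,6,9,10-hexahydro-2H-oxecin-2-one | O=C/C=C/[C@H]1C/C=C\CCCCC(=O)O1 | intermediate
12 | (Z)-hex-3-en-1-ol | CC/C=C\CCO | starting material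
13 | (Z)-1-iodohex-3-ene | CC/C=C\CCI | intermediate
14 | [(Z)-hex-3-enyl]triphenylphosphonium iodide | CC/C=C\CC[P+](c1ccccc1)(c1ccccc1)c1ccccc1.[I-] | intermediate
15 | (Z)-hex-3-enylidenetriphenylphosphorane | CC/C=C\CC=P(c1ccccc1)(c1ccccc1)c1ccccc1 | intermediate
16 | (7Z,10R)-10-[(1E,3Z,6Z)-nona-1,3,6-trienyl]-3,4,5,6,9,10-hexahydro-2H-oxecin-2-one | CC/C=C\C/C=C\C=C\[C@H]1C/C=C\CCCCC(=O)O1 | intermediate
17 | phloroglucinol | Oc1cc(O)cc(O)c1 | starting material
18 | 1,3,5-tris(methoxymethoxy)benzene | COCOc1cc(OCOC)cc(OCOC)c1 | intermediate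
19 | 2-lithio-1,3,5-tris(methoxymethoxy)benzene | [Li]c1c(OCOC)cc(OCOC)cc1OCOC | intermediate
20 | (6Z,9R,10E,12Z,15Z)-9-hydroxy-1-[2,4,6-tris(methoxymethoxy)phenyl]octadeca-6,10,12,15-tetraen-1-one | CC/C=C\C/C=C\C=C\[C@H](O)C/C=C\CCCCC(=O)c1c(OCOC)cc(OCOC)cc1OCOC | intermediate
21 | (6Z,9R,10E,12Z,15Z)-9-(trimethylsilyloxy)-1-[2,4,6-tris(trimethylsilyloxy)phenyl]octadeca-6,10,12,15-tetraen-1-one | CC/C=C\C/C=C\C=C\[C@H](O[Si](C)(C)C)C/C=C\CCCCC(=O)c1c(O[Si](C)(C)C)cc(O[Si](C)(C)C)cc1O[Si](C)(C)C | intermediate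
22 | (6Z,9R,10E,12Z,15Z)-9-hydroxy-1-(2,4,6-trihydroxyphenyl)octadeca-6,10,12,15-tetraen-1-one | CC/C=C\C/C=C\C=C\[C@H](O)C/C=C\CCCCC(=O)c1c(O)cc(O)cc1O | target

Total step count: 13.
Longest linear sequence: 10 steps from (S)-glycidol (steps 1–7, 10, 12, 13).

Steps most likely to fail

Step 4. Intermolecular metathesis may outrun closure of the strained medium ring and give oligomers, or the ring may close with incomplete cis selectivity at C6=C7. Fallback, from 4 back to 7: the alkene geometry is set on an open chain by a Wittig reaction and the ring is closed at the ester bond instead.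
- Alcohol 4 is silylated (TBSCl, imidazole, DMF) to (R)-tert-butyl{[1-(4-methoxybenzyloxy)pent-4-en-2-yl]oxy}dimethylsilane F1.
- Lemieux–Johnson cleavage (OsO4 cat., NaIO4, 2,6-lutidine, dioxane/H2O) gives (R)-3-(tert-butyldimethylsilyloxy)-4-(4-methoxybenzyloxy)butanal F2.
- Commercial (5-carboxypentyl)triphenylphosphonium bromide and two equivalents of NaN(SiMe3)2 in THF at −78 °C give sodium 6-(triphenylphosphoranylidene)hexanoate F3. Its Z-selective Wittig reaction with F2 should give (R,Z)-9-(tert-butyldimethylsilyloxy)-10-(4-methoxybenzyloxy)dec-6-enoic acid F4.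
- TBAF in THF frees (R,Z)-9-hydroxy-10-(4-methoxybenzyloxy)dec-6-enoic acid F5.
- Yamaguchi lactonisation (2,4,6-trichlorobenzoyl chloride, Et3N, THF; then slow addition to DMAP in toluene at reflux, high dilution) passes through the 2,4,6-trichlorobenzoic mixed anhydride F6 and closes lactone 7.

Step 12. The hindered aryllithium may deprotonate the lactone at C2 instead of adding, or add too slowly to the s-trans medium-ring ester, so that the lactone is returned. Fallback, from 16 back to 20: the acyl donor is changed to a Weinreb amide.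
- Lactone 16 is opened with MeNH(OMe)·HCl and iPrMgCl in THF at −20 °C to (6Z,9R,10E,12Z,15Z)-9-hydroxy-N-methoxy-N-methyloctadeca-6,10,12,15-tetraenamide F7.
- F7 is treated with excess aryllithium 19 in THF at −78 → 0 °C; the first equivalent forms the C9 lithium alkoxide. The chelated tetrahedral intermediate releases ketone 20 on aqueous quench.

Step 13. The dienylic C9 oxygen may ionise under the Lewis-acidic conditions, with allylic transposition, elimination or loss of configuration, or the para acetal may cleave incompletely. Fallback, from 7 back to 22: the aryl ketone is installed and the acetals are removed before the diene exists, and the end game uses fluoride only.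
- Aryllithium 19 opens lactone 7 (THF, −78 → −30 °C) to (R,Z)-9-hydroxy-10-(4-methoxybenzyloxy)-1-[2,4,6-tris(methoxymethoxy)phenyl]dec-6-en-1-one F8.
- HCl in MeOH at rt removes the three acetals and gives (R,Z)-9-hydroxy-10-(4-methoxybenzyloxy)-1-(2,4,6-trihydroxyphenyl)dec-6-en-1-one F9.
- TBSOTf and 2,6-lutidine (CH2Cl2, 0 °C) give the tetrakis(tert-butyldimethylsilyl) ether F10.
- DDQ (CH2Cl2/pH 7 buffer) gives (R,Z)-9-(tert-butyldimethylsilyloxy)-10-hydroxy-1-[2,4,6-tris(tert-butyldimethylsilyloxy)phenyl]dec-6-en-1-one F11.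
- Dess–Martin oxidation gives the corresponding (R,Z)-2-silyloxy-10-oxo-10-aryldec-4-enal F12.
- Wittig reaction with 10 gives the (2E,4R,6Z)-4-silyloxy-12-oxo-12-aryldodeca-2,6-dienal F13.
- Z-selective Wittig reaction with ylide 15 (from 14, NaN(SiMe3)2, THF, −78 °C) gives the tetrakis(tert-butyldimethylsilyl) ether of the target F14.
- TBAF buffered with AcOH in THF (0 °C → rt) removes all four silyl groups and gives 22.

Further compounds
F1 | step 4 | (R)-tert-butyl{[1-(4-methoxybenzyloxy)pent-4-en-2-yl]oxy}dimethylsilane | COc1ccc(COC[C@H](O[Si](C)(C)C(C)(C)C)CC=C)cc1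
F2 | step 4 | (R)-3-(tert-butyldimethylsilyloxy)-4-(4-methoxybenzyloxy)butanal | COc1ccc(COC[C@H](O[Si](C)(C)C(C)(C)C)CC=O)cc1
F3 | step 4 | sodium 6-(triphenylphosphoranylidene)hexanoate | [Na+].[O-]C(=O)CCCCC=P(c1ccccc1)(c1ccccc1)c1ccccc1
F4 | step 4 | (R,Z)-9-(tert-butyldimethylsilyloxy)-10-(4-methoxybenzyloxy)dec-6-enoic acid | COc1ccc(COC[C@H](O[Si](C)(C)C(C)(C)C)C/C=C\CCCCC(=O)O)cc1
F5 | step 4 | (R,Z)-9-hydroxy-10-(4-methoxybenzyloxy)dec-6-enoic acid | COc1ccc(COC[C@H](O)C/C=C\CCCCC(=O)O)cc1
F6 | step 4 | (R,Z)-9-hydroxy-10-(4-methoxybenzyloxy)dec-6-enoic 2,4,6-trichlorobenzoic anhydride | COc1ccc(COC[C@H](O)C/C=C\CCCCC(=O)OC(=O)c2c(Cl)cc(Cl)cc2Cl)cc1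
F7 | step 12 | (6Z,9R,10E,12Z,15Z)-9-hydroxy-N-methoxy-N-methyloctadeca-6,10,12,15-tetraenamide | CC/C=C\C/C=C\C=C\[C@H](O)C/C=C\CCCCC(=O)N(C)OC
F8 | step 13 | (R,Z)-9-hydroxy-10-(4-methoxybenzyloxy)-1-[2,4,6-tris(methoxymethoxy)phenyl]dec-6-en-1-one | COc1ccc(COC[C@H](O)C/C=C\CCCCC(=O)c2c(OCOC)cc(OCOC)cc2OCOC)cc1
F9 | step 13 | (R,Z)-9-hydroxy-10-(4-methoxybenzyloxy)-1-(2,4,6-trihydroxyphenyl)dec-6-en-1-one | COc1ccc(COC[C@H](O)C/C=C\CCCCC(=O)c2c(O)cc(O)cc2O)cc1
F10 | step 13 | (R,Z)-9-(tert-butyldimethylsilyloxy)-10-(4-methoxybenzyloxy)-1-[2,4,6-tris(tert-butyldimethylsilyloxy)phenyl]dec-6-en-1-one | COc1ccc(COC[C@H](O[Si](C)(C)C(C)(C)C)C/C=C\CCCCC(=O)c2c(O[Si](C)(C)C(C)(C)C)cc(O[Si](C)(C)C(C)(C)C)cc2O[Si](C)(C)C(C)(C)C)cc1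
F11 | step 13 | (R,Z)-9-(tert-butyldimethylsilyloxy)-10-hydroxy-1-[2,4,6-tris(tert-butyldimethylsilyloxy)phenyl]dec-6-en-1-one | OC[C@H](O[Si](C)(C)C(C)(C)C)C/C=C\CCCCC(=O)c1c(O[Si](C)(C)C(C)(C)C)cc(O[Si](C)(C)C(C)(C)C)cc1O[Si](C)(C)C(C)(C)C
F12 | step 13 | (R,Z)-2-(tert-butyldimethylsilyloxy)-10-oxo-10-[2,4,6-tris(tert-butyldimethylsilyloxy)phenyl]dec-4-enal | O=C[C@H](O[Si](C)(C)C(C)(C)C)C/C=C\CCCCC(=O)c1c(O[Si](C)(C)C(C)(C)C)cc(O[Si](C)(C)C(C)(C)C)cc1O[Si](C)(C)C(C)(C)C
F13 | step 13 | (2E,4R,6Z)-4-(tert-butyldimethylsilyloxy)-12-oxo-12-[2,4,6-tris(tert-butyldimethylsilyloxy)phenyl]dodeca-2,6-dienal | O=C/C=C/[C@H](O[Si](C)(C)C(C)(C)C)C/C=C\CCCCC(=O)c1c(O[Si](C)(C)C(C)(C)C)cc(O[Si](C)(C)C(C)(C)C)cc1O[Si](C)(C)C(C)(C)C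
F14 | step 13 | (6Z,9R,10E,12Z,15Z)-9-(tert-butyldimethylsilyloxy)-1-[2,4,6-tris(tert-butyldimethylsilyloxy)phenyl]octadeca-6,10,12,15-tetraen-1-one | CC/C=C\C/C=C\C=C\[C@H](O[Si](C)(C)C(C)(C)C)C/C=C\CCCCC(=O)c1c(O[Si](C)(C)C(C)(C)C)cc(O[Si](C)(C)C(C)(C)C)cc1O[Si](C)(C)C(C)(C)C
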